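## Structural features

The target is a 3-arylcoumarin: a benzene ring (ring A: C4a, C5, C6, C7, C8, C8a) fused to a 2-pyranone (O1, C2, C3, C4), with a 2,4-dihydroxyphenyl ring (ring B) joined to C3 by one sp2–sp2 bond. There is no stereocentre, and the only alkene outside the rings, in the prenyl chain, ends in two identical methyl groups, so no configuration has to be controlled. Ring A is the dense part: C4a carries C4, C5 a free hydroxyl, C6 the prenyl group, C7 a methoxy group, C8 a hydrogen and C8a the lactone oxygen. This is a phloroglucinol whose three oxygens are all different and whose prenyl group sits between two of them. The fragile elements are the prenyl group next to the free C5 phenol (acid closes the pair to a chroman), the lactone (opened by hydroxide) and the three electron-rich phenols. The real difficulty is regiochemical: telling the three oxygens of ring A apart and placing the prenyl group at C6 and not at C8. The key step reads C5(OH)–C6(prenyl)–C7(OMe) as the carbonyl carbon of a ketene followed by the alkyl-bearing and the oxygen-bearing carbons of an ynol ether, and reads C8–C8a(O1)–C4a as the CH carbon and the C6=C5 bond of a (2-oxopyran-6-yl)ketene, so ring A and its four substituents are written onto a preformed pyranone in one operation.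

## Logic of the disconnections

**20 from 19.** The two aryl O–Si bonds on ring B are cut last. The cut sits there because the only operation after ring A should run near neutrality: acid would close the C6 prenyl group onto the C5 hydroxyl, and hydroxide would open the lactone. The gain is that ring B travels as a non-nucleophilic, ketene-inert bis-silyl ether, while the C5 hydroxyl needs no protection because it is formed free in the ring-forming step. The forward step must be a buffered fluoride desilylation.

**19 from 9 and 14.** Four bonds of ring A are cut together: C8–C8a, C7–C8, C5–C6 and C4a–C5. The reason is the polarity match described above. The gain is the largest of the route: a pentasubstituted benzene with three different oxygens collapses to a monocyclic pyranone bearing a two-carbon diazo ketone and to an eight-carbon ynol ether, and no regiochemical decision about ring A remains. The forward step must achieve migration of the pyranonyl group in the Wolff rearrangement, one orientation of the ketene–alkyne cycloaddition, and closure onto pyranone C5. It must also discriminate the ynol ether from the prenyl alkene and spare the pyranone as diene and as chromophore.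

**9 from 7.** The bond between the acyl carbon and the diazomethyl carbon is cut, back to a carboxylic acid. Diazo ketones come reliably from activated acids, and the acid is a robust, storable intermediate. The forward step must activate the acid without releasing strong acid onto the silyl ethers, and C-acylation must outrun dipolar cycloaddition to the pyranone.

**7 from 6 and 3.** The C3–C1' bond between the pyranone and ring B is cut. It is an sp2–sp2 bond at the α-carbon of an unsaturated lactone, ideal for cross-coupling, and the cut divides the precursor into two six-membered rings of similar size. The forward coupling must tolerate a free carboxylic acid, a base-sensitive pyranone and a hindered ortho-silyloxy boronate.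

**6 from 4.** The C3–Br bond is cut. C3 is the nucleophilic terminus of the ring dienol ether, so electrophilic halogenation should find it, and 4 is purchasable. The forward step must favour C3 over C5.

**3 from 2, and 2 from 1.** The C–B bond and then the two O–Si bonds are cut. The bromine of 1 already marks the carbon that becomes C1', ortho to one oxygen and para to the other. The borylation must avoid an ortho-metalated aryl silyl ether, in which silicon can migrate from oxygen to carbon.

**14 from 10 and 11.** The C(sp)–CH2 bond and the CH3O–C(sp) bond are cut. 13 is available from 10 through 12 by substitution and elimination, and 11 supplies the prenyl group, so two bulk chemicals and a methoxide source remain. The alkylation must go at the primary allylic carbon, the skipped enyne must not be isomerized by base, and the volatile product must be isolated with care.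

## Other disconnections considered

**Alternative 1:** The cut runs through the lactone ring. O1–C8a and C4a–C4 come from insertion of an aryne into the C=O bond of N,N-dimethylformamide A4; C3–C4 and O1–C2 come from the enolate of the arylacetate A3.
- Forward step: fluoride would release the aryne from the ortho-silylaryl triflate A2. The carbonyl oxygen of A4 would add to the aryne carbon remote from the allyloxy group, the resulting ortho-quinone methide would take up the enolate of A3, and lactonization with expulsion of the amino group would give the coumarin A1.
- In its favour: the heterocycle and the C3–aryl bond form in one flask from the three pieces A2, A3 and A4. The alkoxy group beside the aryne gives dependable regiochemistry. The allyl ether at O5 is set up for a Claisen rearrangement that can only go to C6.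
- Against it here: A1 still lacks the prenyl group, so Claisen rearrangement and olefin cross-metathesis must follow. A2 needs regiocontrolled silylation and triflation of a 1,3,5-trioxygenated benzene. A3 is a much weaker carbon acid than the 1,3-dicarbonyl partners usual for this three-component reaction. The methoxymethyl ethers must finally be removed with acid in the presence of the prenyl group and the free C5 phenol.
- Comparison: on structure, the chosen plan fixes OH, prenyl, OMe and O1 in the ring-forming event, while this one fixes only the lactone. On mechanism, the aryne route is the better of the two in precedent and needs neither a diazo compound nor light; in convergence it is the equal of the chosen plan. On step economy it is behind: about five steps to A2 and three after A1, against one step after the key step of the chosen plan.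

**Alternative 2:** The cut removes C2 as carbon dioxide A7, breaking C2–C3 and O1–C2, and leaves the stilbene A6, whose ring A is symmetric.
- Forward step: Pd(OAc)2 and Cs2CO3 under A7 would form a phenoxide-bound alkenylpalladium species at the C3–H bond cis to ring A. Insertion of A7 and lactonization would give A5.
- In its favour: the two hydroxyls of ring A in A6 are equivalent, so the lactone can close only one way and the C5 hydroxyl appears unprotected. A6 is a short Wittig or Heck product. The reagents are cheap and benign.
- Against it here: the known carboxylation concerns the terminal =CH2 of α-substituted 2-hydroxystyrenes, whereas here an internal, aryl-substituted alkenyl C–H bond must be palladated. The same divalent palladium phenoxide could instead cyclize oxidatively to a benzofuran. Above all, A5 has no prenyl group. Its introduction at C6, in competition with C8 and with oxygen, would need allylation, Claisen rearrangement and metathesis, followed by acidic removal of the methoxymethyl groups.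
- Comparison: on structure, the symmetric design settles which oxygen becomes O1 as cleanly as the chosen plan does, an equal point, but it postpones the C6-against-C8 problem that the chosen plan solves inside the ring-forming step. On mechanism it is the better in simplicity and safety of reagents; both plans carry one untested extension of scope. On step economy it is probably shorter up to its key step but needs about four steps afterwards, so the total is higher.

**Alternative 3:** The same benzannulation is turned onto ring B. C5'–C6', C4'–C5', C2'–C3' and C1'–C2' are cut, leaving the coumarinyl vinyl diazo ketone A9 and the ethynyl ether A10.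
- Forward step: light-induced Wolff rearrangement of A9 to a vinylketene, [2+2] addition of A10, 4π opening, 6π closure and tautomerization would give A8, with O2' free and O4' carrying the 2-(trimethylsilyl)ethyl group.
- In its favour: vinylketenes from α,β-unsaturated diazo ketones are the best-precedented partners of this reaction. A terminal alkoxyacetylene is highly reactive and regioselective. The 6π closure disturbs no aromatic ring. On mechanism and precedent this alternative is the better of the two.
- Against it here: it spends the ring-forming step on the simple ring, which is available ready-made in 1. Ring A, with its three different oxygens and its prenyl group, is left to classical chemistry before A9 can be assembled. The differentiation of O2' from O4' that it offers is not needed, since both are free in the target. The extended coumarinyl enone chromophore of A9 is at least as exposed to unwanted photochemistry as the pyranone of 9.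
- Comparison: on structure, the chosen plan applies the benzannulation where the substitution problem lies, and this one where it does not. On step economy, the linear sequence to A9 would be roughly twice that to 9. After the key step both plans need only fluoride-type deprotection, an equal point.

Key step: step 7

Remark: the bromine adduct 5 is assumed to be the trans-3,4-dibromide, the adduct whose loss of HBr leads to the 3-bromide; compounds 1, 4, 10 and 11 and the starting materials of the fallbacks are taken as purchasable.

## Route

Step 1
Reactants: 1 4-bromoresorcinol (4-bromobenzene-1,3-diol)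
Product: 2 1-bromo-2,4-bis(triisopropylsilyloxy)benzene
Conditions: TIPSCl (2.4 equiv), imidazole (5 equiv), DMF, 40 °C
Reagents that add atoms: triisopropylsilyl chloride, CC(C)[Si](Cl)(C(C)C)C(C)C
Why: Imidazole-promoted O-silylation of both phenols. The hindered silyl ethers should pass the aqueous phosphate of step 4 and the acid chloride chemistry of step 5, do not react with ketenes, and leave under buffered fluoride, so no acid ever meets the prenyl group.

Step 2
Reactants: 2 1-bromo-2,4-bis(triisopropylsilyloxy)benzene
Product: 3 2-[2,4-bis(triisopropylsilyloxy)phenyl]-4,4,5,5-tetramethyl-1,3,2-dioxaborolane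
Conditions: B2pin2 (1.3 equiv), Pd(OAc)2 (3 mol %), SPhos (6 mol %), KOAc (3 equiv), 1,4-dioxane, 90 °C
Reagents that add atoms: bis(pinacolato)diboron, CC1(C)OB(OC1(C)C)B1OC(C)(C)C(C)(C)O1
Why: Miyaura borylation of the aryl bromide by zerovalent palladium formed from Pd(OAc)2 and the biaryl phosphine, which suits an electron-rich, ortho-substituted bromide. The catalytic route avoids an ortho-lithiated aryl silyl ether, which could suffer O-to-C silyl migration.

Step 3
Reactants: 4 2-oxo-2H-pyran-6-carboxylic acid
Product: 6 3-bromo-2-oxo-2H-pyran-6-carboxylic acid, via trans-3,4-dibromide 5 (not isolated)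
Conditions: Br2 (1.05 equiv), CH2Cl2/MeCN, 0 °C to rt; Et3N (2.2 equiv), 0 °C; 1 M HCl work-up
Reagents that add atoms: bromine, BrBr
Why: Electrophilic bromination of a 2-pyranone by addition and elimination. C3 is the α-carbon of the lactone and the terminus of the O1–C6=C5–C4=C3 dienol ether, whereas C5 is deactivated as the β-carbon of the acrylic acid unit. Loss of HBr from 5 through its acidic C3–H should leave bromine at C3.

Step 4
Reactants: 6 3-bromo-2-oxo-2H-pyran-6-carboxylic acid; 3 2-[2,4-bis(triisopropylsilyloxy)phenyl]-4,4,5,5-tetramethyl-1,3,2-dioxaborolane (1.5 equiv)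
Product: 7 3-[2,4-bis(triisopropylsilyloxy)phenyl]-2-oxo-2H-pyran-6-carboxylic acid
Conditions: Pd(OAc)2 (5 mol %), SPhos (10 mol %), K3PO4 (3.5 equiv), toluene/H2O (10:1), 60 °C; citric acid work-up
Reagents that add atoms: none
Why: Suzuki–Miyaura coupling at the C3–Br bond, an α-bromo enone type bond that should add readily to zerovalent palladium. The substrate reacts as its carboxylate, which lowers the electrophilicity of the pyranone toward aqueous base; phosphate is mild enough for aryl triisopropylsilyl ethers, and the mildly acidic work-up would re-close any ring-opened material.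

Step 5
Reactants: 7 3-[2,4-bis(triisopropylsilyloxy)phenyl]-2-oxo-2H-pyran-6-carboxylic acid
Product: 9 6-(2-diazoacetyl)-3-[2,4-bis(triisopropylsilyloxy)phenyl]-2H-pyran-2-one, via acid chloride 8 (not isolated)
Conditions: 1-chloro-N,N,2-trimethylprop-1-en-1-amine (1.2 equiv), CH2Cl2, 0 °C to rt; TMSCHN2 (2 equiv), MeCN/THF, 0 °C to rt, dark
Reagents that add atoms: (trimethylsilyl)diazomethane, C[Si](C)(C)C=[N+]=[N-]
Why: The α-chloroenamine converts the acid into acid chloride 8 without releasing HCl. C-acylation of the silyl diazomethane (the acylation stage of the Arndt–Eistert sequence), with loss of silicon to chloride, gives the diazo ketone. The silyl reagent replaces diazomethane and, being bulkier, should be slower in dipolar cycloaddition to the pyranone.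

Step 6
Reactants: 10 trichloroethylene; 11 prenyl bromide (1-bromo-3-methylbut-2-ene)
Product: 14 1-methoxy-5-methylhex-4-en-1-yne, via (E)-1,2-dichloro-1-methoxyethene 12 (not isolated), via lithium methoxyacetylide 13 (not isolated)
Conditions: KH, MeOH (1 equiv), THF, 0 °C; 10, −50 °C to rt; n-BuLi (2.3 equiv), −78 to −40 °C; 11, DMPU, −40 °C to rt; distillation at reduced pressure
Reagents that add atoms: methanol, CO
Why: Methoxide substitutes trichloroethylene by elimination and re-addition to give 12. Two equivalents of n-BuLi then effect dehydrochlorination and chlorine–lithium exchange to acetylide 13, and SN2 alkylation at the primary carbon of the allylic bromide gives the ynol ether. A methyl ynol ether has no β-hydrogen in its alkoxy group and so cannot fragment by retro-ene reaction on heating.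

Step 7
Reactants: 9 6-(2-diazoacetyl)-3-[2,4-bis(triisopropylsilyloxy)phenyl]-2H-pyran-2-one; 14 1-methoxy-5-methylhex-4-en-1-yne
Product: 19 5-hydroxy-7-methoxy-6-(3-methylbut-2-en-1-yl)-3-[2,4-bis(triisopropylsilyloxy)phenyl]-2H-chromen-2-one, via pyranonylketene 15 (not isolated), via 3-methoxycyclobutenone 16 (not isolated), via dienylketene 17 (not isolated), via cyclohexadienone 18 (not isolated)
Conditions: 14 (2 equiv), hν (420–450 nm LED), degassed CH2Cl2, 20 °C; evaporation under high vacuum (removes excess 14); toluene, 100 °C
Reagents that add atoms: none
Why: Proposed new method: the closest known reaction type is the photochemical Wolff variant of the Danheiser benzannulation, in which aryl-, heteroaryl- and vinylketenes from diazo ketones combine with alkoxy- and siloxyalkynes; new here is a 2-pyranon-6-yl group as the unsaturated partner of the ketene. Light at the long-wavelength edge of the diazo ketone absorption should expel N2 with migration of the pyranonyl group (C8–C8a) to give ketene 15; the nucleophilic, prenyl-bearing carbon of 14 then bonds to the ketene carbonyl carbon and the oxygen-bearing carbon to the ketene α-carbon (C5–C6 and C7–C8), an orientation fixed by the polarization of both partners, giving racemic cyclobutenone 16. On warming, reversible conrotatory 4π opening should give dienylketene 17, and because only the isomer with the pyranone turned inward can go on, the reversibility funnels material to it. Ring A then closes by thermal disrotatory 6π electrocyclization of the ketene carbon onto pyranone C5 (C4a–C5), the only carbon ortho to the ketene-bearing position, to give 18, whose enolization to phenol 19 is irreversible and trades the weak aromaticity of the pyranone for a benzene ring. No stereocentre survives, since the sp3 carbons of 16 and 18 are racemic and are erased on aromatization. Three selectivities are needed: the ynol ether must outcompete the prenyl alkene for the ketene (secured by its far higher nucleophilicity); the electron-poor pyranone diene must not add 14 in an inverse-demand Diels–Alder reaction (secured by irradiating at room temperature and stripping excess 14 before heating); and the pyranone and coumarin chromophores must not be photolysed (secured by long-wavelength light and by keeping the thermal stage dark). Acylation of 19 by ketene should be minimal because the phenol appears only in the thermal stage, after 15 has been consumed.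

Step 8
Reactants: 19 5-hydroxy-7-methoxy-6-(3-methylbut-2-en-1-yl)-3-[2,4-bis(triisopropylsilyloxy)phenyl]-2H-chromen-2-one
Product: 20 3-(2,4-dihydroxyphenyl)-5-hydroxy-7-methoxy-6-(3-methylbut-2-en-1-yl)-2H-chromen-2-one (target)
Conditions: TBAF (2.5 equiv), AcOH (3 equiv), THF, 0 °C to rt
Reagents that add atoms: none
Why: Fluoride-induced cleavage of the two aryl silyl ethers (desilylation), with acetic acid buffering the phenoxides so the lactone is not opened. No acid strong enough to cyclize the prenyl group onto the C5 hydroxyl is present, and no stereocentre arises.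

## Compound list

1 | 4-bromoresorcinol (4-bromobenzene-1,3-diol) | Oc1ccc(Br)c(O)c1 | starting material
2 | 1-bromo-2,4-bis(triisopropylsilyloxy)benzene | Brc1ccc(O[Si](C(C)C)(C(C)C)C(C)C)cc1O[Si](C(C)C)(C(C)C)C(C)C | intermediate
3 | 2-[2,4-bis(triisopropylsilyloxy)phenyl]-4,4,5,5-tetramethyl-1,3,2-dioxaborolane | CC1(C)OB(c2ccc(O[Si](C(C)C)(C(C)C)C(C)C)cc2O[Si](C(C)C)(C(C)C)C(C)C)OC1(C)C | intermediate
4 | 2-oxo-2H-pyran-6-carboxylic acid | OC(=O)c1cccc(=O)o1 | starting material
5 | trans-3,4-dibromo-2-oxo-3,4-dihydro-2H-pyran-6-carboxylic acid (racemic, one enantiomer drawn) | OC(=O)C1=C[C@@H](Br)[C@H](Br)C(=O)O1 | intermediate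
6 | 3-bromo-2-oxo-2H-pyran-6-carboxylic acid | OC(=O)c1ccc(Br)c(=O)o1 | intermediate
7 | 3-[2,4-bis(triisopropylsilyloxy)phenyl]-2-oxo-2H-pyran-6-carboxylic acid | OC(=O)c1ccc(-c2ccc(O[Si](C(C)C)(C(C)C)C(C)C)cc2O[Si](C(C)C)(C(C)C)C(C)C)c(=O)o1 | intermediate
8 | 3-[2,4-bis(triisopropylsilyloxy)phenyl]-2-oxo-2H-pyran-6-carbonyl chloride | ClC(=O)c1ccc(-c2ccc(O[Si](C(C)C)(C(C)C)C(C)C)cc2O[Si](C(C)C)(C(C)C)C(C)C)c(=O)o1 | intermediate
9 | 6-(2-diazoacetyl)-3-[2,4-bis(triisopropylsilyloxy)phenyl]-2H-pyran-2-one | [N-]=[N+]=CC(=O)c1ccc(-c2ccc(O[Si](C(C)C)(C(C)C)C(C)C)cc2O[Si](C(C)C)(C(C)C)C(C)C)c(=O)o1 | intermediate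
10 | trichloroethylene | ClC=C(Cl)Cl | starting material
11 | prenyl bromide (1-bromo-3-methylbut-2-ene) | CC(C)=CCBr | starting material
12 | (E)-1,2-dichloro-1-methoxyethene | CO/C(Cl)=C\Cl | intermediate
13 | lithium methoxyacetylide (lithium 2-methoxyethynide) | [Li]C#COC | intermediate
14 | 1-methoxy-5-methylhex-4-en-1-yne | COC#CCC=C(C)C | intermediate
15 | 6-(2-oxoethenyl)-3-[2,4-bis(triisopropylsilyloxy)phenyl]-2H-pyran-2-one (pyranonylketene) | O=C=Cc1ccc(-c2ccc(O[Si](C(C)C)(C(C)C)C(C)C)cc2O[Si](C(C)C)(C(C)C)C(C)C)c(=O)o1 | intermediate
16 | 6-[2-methoxy-3-(3-methylbut-2-en-1-yl)-4-oxocyclobut-2-en-1-yl]-3-[2,4-bis(triisopropylsilyloxy)phenyl]-2H-pyran-2-one (racemic) | COC1=C(CC=C(C)C)C(=O)C1c1ccc(-c2ccc(O[Si](C(C)C)(C(C)C)C(C)C)cc2O[Si](C(C)C)(C(C)C)C(C)C)c(=O)o1 | intermediate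
17 | 6-[(1E)-2-methoxy-6-methyl-3-(oxomethylidene)hepta-1,5-dien-1-yl]-3-[2,4-bis(triisopropylsilyloxy)phenyl]-2H-pyran-2-one (dienylketene) | O=C=C(CC=C(C)C)/C(OC)=C\c1ccc(-c2ccc(O[Si](C(C)C)(C(C)C)C(C)C)cc2O[Si](C(C)C)(C(C)C)C(C)C)c(=O)o1 | intermediate
18 | 7-methoxy-6-(3-methylbut-2-en-1-yl)-3-[2,4-bis(triisopropylsilyloxy)phenyl]-4aH-chromene-2,5-dione (racemic at C4a) | COC1=C(CC=C(C)C)C(=O)C2C=C(c3ccc(O[Si](C(C)C)(C(C)C)C(C)C)cc3O[Si](C(C)C)(C(C)C)C(C)C)C(=O)OC2=C1 | intermediate
19 | 5-hydroxy-7-methoxy-6-(3-methylbut-2-en-1-yl)-3-[2,4-bis(triisopropylsilyloxy)phenyl]-2H-chromen-2-one | COc1cc2oc(=O)c(-c3ccc(O[Si](C(C)C)(C(C)C)C(C)C)cc3O[Si](C(C)C)(C(C)C)C(C)C)cc2c(O)c1CC=C(C)C | intermediate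
20 | 3-(2,4-dihydroxyphenyl)-5-hydroxy-7-methoxy-6-(3-methylbut-2-en-1-yl)-2H-chromen-2-one | COc1cc2oc(=O)c(-c3ccc(O)cc3O)cc2c(O)c1CC=C(C)C | target

## Step count and least certain steps

Total: 8 steps. Longest linear sequence: 6 steps (steps 1, 2, 4, 5, 7 and 8, from 1 to 20). The pyranone branch (steps 3, 4, 5, 7, 8) and the ynol ether branch (steps 6, 7, 8) are shorter.

**Step 7 (key step, the one labelled as a proposed new method).** The pyranone is at once chromophore, diene and 2π partner, so the 6π closure onto it may be outrun by other processes: inverse-demand Diels–Alder addition of the ynol ether to the pyranone with loss of CO2, photochemical valence isomerization or ring opening of the pyranone, or sluggish migration of the electron-poor pyranonyl group in the Wolff step. The fallback uses known chemistry, sets out from 2 and returns at 19. Purchased 2,6-dihydroxy-4-methoxybenzaldehyde F1, whose two hydroxyls are equivalent, would be mono-allylated (allyl bromide, K2CO3, acetone) to 2-(allyloxy)-6-hydroxy-4-methoxybenzaldehyde F2. Knoevenagel condensation with Meldrum's acid (piperidinium acetate, EtOH, reflux) would give 5-(allyloxy)-7-methoxy-2-oxo-2H-chromene-3-carboxylic acid F3. Decarboxylative cross-coupling of F3 with 2 (PdBr2, bis[2-(diphenylphosphino)phenyl] ether, Ag2CO3, toluene/DMA, 150 °C) would give 5-(allyloxy)-7-methoxy-3-[2,4-bis(triisopropylsilyloxy)phenyl]-2H-chromen-2-one F4. Claisen rearrangement (N,N-diethylaniline, 190 °C), which can only reach C6, would give 6-allyl-5-hydroxy-7-methoxy-3-[2,4-bis(triisopropylsilyloxy)phenyl]-2H-chromen-2-one F5. Cross-metathesis with 2-methyl-2-butene (second-generation Grubbs catalyst RuCl2(=CHPh)(H2IMes)(PCy3), CH2Cl2, 40 °C) would then give 19.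

**Step 3.** Bromination may be slow or poorly regioselective (C5 against C3), because the carboxyl group deactivates both nucleophilic positions of the ring. The fallback sets out from 3 as the coupling partner and returns at 7, with the C3 substituent fixed by the starting material. 3-Hydroxy-2-oxo-2H-pyran-6-carboxylic acid F6 would be esterified (MeOH, H2SO4) to methyl 3-hydroxy-2-oxo-2H-pyran-6-carboxylate F7 and converted (Tf2O, pyridine, CH2Cl2, −20 °C) into methyl 2-oxo-3-(trifluoromethylsulfonyloxy)-2H-pyran-6-carboxylate F8. Anhydrous Suzuki–Miyaura coupling with 3 (Pd(OAc)2, SPhos, K3PO4, toluene, 70 °C) would give methyl 3-[2,4-bis(triisopropylsilyloxy)phenyl]-2-oxo-2H-pyran-6-carboxylate F9, and neutral ester cleavage (Me3SnOH, 1,2-dichloroethane, 70 °C) would give 7.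

**Step 4.** Likely failures are opening of the pyranone by the aqueous base, protodeboronation of the electron-rich hindered boronate, and partial loss of silyl ethers. The fallback sets out from 6 and returns at 7, and removes water and free acid from the coupling. 6 would be converted with tert-butyl 2,2,2-trichloroacetimidate (CH2Cl2/cyclohexane, rt) into tert-butyl 3-bromo-2-oxo-2H-pyran-6-carboxylate F10 and coupled with 3 under anhydrous conditions (Pd(OAc)2, SPhos, K3PO4, toluene, 80 °C) to tert-butyl 3-[2,4-bis(triisopropylsilyloxy)phenyl]-2-oxo-2H-pyran-6-carboxylate F11. The ester would be cleaved with TFA and Et3SiH in CH2Cl2 at 0 °C to give 7. The pyranone and the aryl silyl ethers should tolerate these conditions, and the silane should reduce the tert-butyl cation to 2-methylpropane before it can alkylate ring B.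

**Step 5.** The diazoalkane may add as a 1,3-dipole to the acyl-activated double bonds of the pyranone, or acylation may stop short. The fallback sets out from 8 and returns at 9 without a diazoalkane. Acid chloride 8 would be coupled with MeZnCl (Pd(PPh3)4, THF, 0 °C, Negishi acylation) to 6-acetyl-3-[2,4-bis(triisopropylsilyloxy)phenyl]-2H-pyran-2-one F12. Its lithium enolate (LiN(SiMe3)2, THF, −78 °C) would be trifluoroacetylated with 2,2,2-trifluoroethyl trifluoroacetate to 4,4,4-trifluoro-1-[3-[2,4-bis(triisopropylsilyloxy)phenyl]-2-oxo-2H-pyran-6-yl]butane-1,3-dione F13. Detrifluoroacetylative diazo transfer (MsN3, Et3N, H2O, MeCN, rt) would give 9.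

**Step 6.** Likely failures are slow C-alkylation of the weakly nucleophilic lithium alkoxyacetylide, base-induced isomerization of the skipped enyne, and loss of the volatile, hydrolytically labile product on isolation. The fallback sets out from 11 and returns at 14 through a different acetylide source and medium. 2-Chloro-1,1-dimethoxyethane F14 would be treated with exactly three equivalents of NaNH2 in liquid NH3 at −33 °C, which removes HCl and methanol in turn and leaves sodium methoxyacetylide F15. 11 would be added to this solution and 14 isolated by distillation.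

## Further compounds

F1 | step 7 | 2,6-dihydroxy-4-methoxybenzaldehyde | COc1cc(O)c(C=O)c(O)c1
F2 | step 7 | 2-(allyloxy)-6-hydroxy-4-methoxybenzaldehyde | C=CCOc1cc(OC)cc(O)c1C=O
F3 | step 7 | 5-(allyloxy)-7-methoxy-2-oxo-2H-chromene-3-carboxylic acid | C=CCOc1cc(OC)cc2oc(=O)c(C(=O)O)cc12
F4 | step 7 | 5-(allyloxy)-7-methoxy-3-[2,4-bis(triisopropylsilyloxy)phenyl]-2H-chromen-2-one | C=CCOc1cc(OC)cc2oc(=O)c(-c3ccc(O[Si](C(C)C)(C(C)C)C(C)C)cc3O[Si](C(C)C)(C(C)C)C(C)C)cc12
F5 | step 7 | 6-allyl-5-hydroxy-7-methoxy-3-[2,4-bis(triisopropylsilyloxy)phenyl]-2H-chromen-2-one | C=CCc1c(OC)cc2oc(=O)c(-c3ccc(O[Si](C(C)C)(C(C)C)C(C)C)cc3O[Si](C(C)C)(C(C)C)C(C)C)cc2c1O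
F6 | step 3 | 3-hydroxy-2-oxo-2H-pyran-6-carboxylic acid | OC(=O)c1ccc(O)c(=O)o1
F7 | step 3 | methyl 3-hydroxy-2-oxo-2H-pyran-6-carboxylate | COC(=O)c1ccc(O)c(=O)o1
F8 | step 3 | methyl 2-oxo-3-(trifluoromethylsulfonyloxy)-2H-pyran-6-carboxylate | COC(=O)c1ccc(OS(=O)(=O)C(F)(F)F)c(=O)o1
F9 | step 3 | methyl 3-[2,4-bis(triisopropylsilyloxy)phenyl]-2-oxo-2H-pyran-6-carboxylate | COC(=O)c1ccc(-c2ccc(O[Si](C(C)C)(C(C)C)C(C)C)cc2O[Si](C(C)C)(C(C)C)C(C)C)c(=O)o1
F10 | step 4 | tert-butyl 3-bromo-2-oxo-2H-pyran-6-carboxylate | CC(C)(C)OC(=O)c1ccc(Br)c(=O)o1
F11 | step 4 | tert-butyl 3-[2,4-bis(triisopropylsilyloxy)phenyl]-2-oxo-2H-pyran-6-carboxylate | CC(C)(C)OC(=O)c1ccc(-c2ccc(O[Si](C(C)C)(C(C)C)C(C)C)cc2O[Si](C(C)C)(C(C)C)C(C)C)c(=O)o1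
F12 | step 5 | 6-acetyl-3-[2,4-bis(triisopropylsilyloxy)phenyl]-2H-pyran-2-one | CC(=O)c1ccc(-c2ccc(O[Si](C(C)C)(C(C)C)C(C)C)cc2O[Si](C(C)C)(C(C)C)C(C)C)c(=O)o1
F13 | step 5 | 4,4,4-trifluoro-1-[3-[2,4-bis(triisopropylsilyloxy)phenyl]-2-oxo-2H-pyran-6-yl]butane-1,3-dione | FC(F)(F)C(=O)CC(=O)c1ccc(-c2ccc(O[Si](C(C)C)(C(C)C)C(C)C)cc2O[Si](C(C)C)(C(C)C)C(C)C)c(=O)o1
F14 | step 6 | 2-chloro-1,1-dimethoxyethane | ClCC(OC)OC
F15 | step 6 | sodium methoxyacetylide | [Na]C#COC
A1 | alternative 1 | 5-(allyloxy)-7-methoxy-3-[2,4-bis(methoxymethoxy)phenyl]-2H-chromen-2-one | COCOc1ccc(-c2cc3c(OCC=C)cc(OC)cc3oc2=O)c(OCOC)c1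
A2 | alternative 1 | 3-(allyloxy)-5-methoxy-2-(trimethylsilyl)phenyl trifluoromethanesulfonate | C=CCOc1cc(OC)cc(OS(=O)(=O)C(F)(F)F)c1[Si](C)(C)C
A3 | alternative 1 | methyl 2-[2,4-bis(methoxymethoxy)phenyl]acetate | COCOc1ccc(CC(=O)OC)c(OCOC)c1
A4 | alternative 1 | N,N-dimethylformamide | CN(C)C=O
A5 | alternative 2 | 5-hydroxy-7-methoxy-3-[2,4-bis(methoxymethoxy)phenyl]-2H-chromen-2-one | COCOc1ccc(-c2cc3c(O)cc(OC)cc3oc2=O)c(OCOC)c1
A6 | alternative 2 | 2-[(E)-2-[2,4-bis(methoxymethoxy)phenyl]ethenyl]-5-methoxybenzene-1,3-diol | COCOc1ccc(/C=C/c2c(O)cc(OC)cc2O)c(OCOC)c1
A7 | alternative 2 | carbon dioxide | O=C=O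
A8 | alternative 3 | 3-[2-hydroxy-4-[2-(trimethylsilyl)ethoxy]phenyl]-7-methoxy-6-(3-methylbut-2-en-1-yl)-5-(triisopropylsilyloxy)-2H-chromen-2-one | COc1cc2oc(=O)c(-c3ccc(OCC[Si](C)(C)C)cc3O)cc2c(O[Si](C(C)C)(C(C)C)C(C)C)c1CC=C(C)C
A9 | alternative 3 | (E)-1-diazo-4-[7-methoxy-6-(3-methylbut-2-en-1-yl)-2-oxo-5-(triisopropylsilyloxy)-2H-chromen-3-yl]but-3-en-2-one | [N-]=[N+]=CC(=O)/C=C/c1cc2c(O[Si](C(C)C)(C(C)C)C(C)C)c(CC=C(C)C)c(OC)cc2oc1=O
A10 | alternative 3 | [2-(ethynyloxy)ethyl]trimethylsilane | C#COCC[Si](C)(C)C
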